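**Retrosynthetic overview**
1. The target is a single 31-membered lactone ring (C1 carbonyl carbon, C2 to C30 methylenes, ring oxygen between C30 and C1). The strategy rests on this unbranched methylene run C2–C30, in which a buta-1,3-diyne at C10–C13 can be hidden and later erased by hydrogenation.
2. Last disconnection: eight hydrogens are removed from C10–C13, leading back to the 31-membered diyne lactone triaconta-10,12-diyn-30-olide.
3. Key disconnection: the C11–C12 bond between the two inner sp carbons. This opens the only ring to the open-chain ester nonadec-18-yn-1-yl undec-10-ynoate, which carries two terminal alkynes.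
4. Ester C1–O disconnection gives commercial undec-10-ynoic acid and the C19 alkynol nonadec-18-yn-1-ol.
5. The alkynol comes from nonadec-2-yn-1-ol by moving the triple bond to the chain end, and that alcohol from propargyl alcohol and 1-bromohexadecane by alkylation at the alkyne carbon.

Key step: step 4

Remark on the chemistry: the target has no stereocentre and no C=C bond, so no stereochemical control is needed; atom numbers follow the lactone chain (C1 carbonyl carbon, C30 carbon on the ring oxygen).

**Step 1**
Reactants: 1 propargyl alcohol (prop-2-yn-1-ol); 2 1-bromohexadecane
Product: 4 nonadec-2-yn-1-ol, via dilithiated propargyl alcohol 3 (not isolated)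
Conditions: 1 (1.3 equiv), n-BuLi (2.6 equiv), THF–DMPU, −78 to 0 °C; then 2, 0 °C to rt; then H2O
Reagents that add atoms: none
Why: Alkylation of the propargyl alcohol dianion: the lithium alkynide carbon is far more nucleophilic than the lithium alkoxide oxygen, so SN2 attack on the primary bromide should form the new C–C bond at carbon only.

**Step 2**
Reactants: 4 nonadec-2-yn-1-ol
Product: 6 nonadec-18-yn-1-ol, via dipotassium alkynide alkoxide 5 (not isolated)
Conditions: KH (4 equiv), H2N(CH2)3NH2–THF, rt (gives KNH(CH2)3NH2); then 4, rt; then H2O, 0 °C
Reagents that add atoms: none
Why: Alkyne zipper reaction: the potassium amide moves the triple bond along the chain by reversible propargyl–allenyl proton shifts, the alkoxide end blocks travel in that direction, and irreversible formation of the terminal potassium alkynide at the far end drains the equilibrium.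

**Step 3**
Reactants: 6 nonadec-18-yn-1-ol; 7 undec-10-ynoic acid
Product: 8 nonadec-18-yn-1-yl undec-10-ynoate
Conditions: DCC (1.1 equiv), DMAP (cat.), CH2Cl2, 0 °C to rt
Reagents that add atoms: none
Why: Steglich esterification: carbodiimide activation of the unhindered acid with DMAP as acyl-transfer catalyst should esterify the primary alcohol under neutral conditions that leave both terminal alkynes untouched.

**Step 4**
Reactants: 8 nonadec-18-yn-1-yl undec-10-ynoate
Product: 9 triaconta-10,12-diyn-30-olide (1-oxacyclohentriaconta-11,13-diyn-2-one)
Conditions: Cu(OAc)2 (anhydrous, 10 equiv), pyridine–Et2O (6:1), 45 °C, 8 added by syringe pump over 12 h (final ca. 1 mM)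
Reagents that add atoms: none
Why: Pyridine and acetate remove the C(sp)–H proton of each copper-bound terminal alkyne, the two alkynide units gather on bridged divalent copper centres, and inner-sphere electron transfer (each divalent copper becoming monovalent copper) joins C11 and C12 as the buta-1,3-diyne. The closest known reaction type is the Glaser–Eglinton oxidative macrocyclisation of ester-tethered alpha,omega-diynes with stoichiometric Cu(OAc)2 in pyridine. The single ring, the 31-membered lactone, is closed end to end by joining the two chain termini; a ring of this size holds the linear four-carbon rod without bending it, and the rod removes several rotors from the closing chain. No stereocentre is formed. The selectivity the step needs is ring closure over intermolecular coupling to dimer and oligomers, which slow addition into a large excess of Cu(OAc)2 should secure by keeping the stationary concentration of free 8 very low while both ends of each added molecule are metalated quickly. Site selectivity follows from the substrate, because the two terminal alkyne C–H bonds are the only acidic positions and the ester and the methylenes do not react with divalent copper under these conditions.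

**Step 5**
Reactants: 9 triaconta-10,12-diyn-30-olide
Product: 10 triacontan-30-olide (1-oxacyclohentriacontan-2-one), the target
Conditions: H2 (1 atm), Pd/C (10%), EtOAc–THF, rt
Reagents that add atoms: none
Why: Heterogeneous catalytic hydrogenation should add four equivalents of H2 across the conjugated diyne; the ester is the only other functional group and is inert, and no stereocentre arises.

**Compound list**
1 | propargyl alcohol (prop-2-yn-1-ol) | C#CCO | starting material
2 | 1-bromohexadecane | CCCCCCCCCCCCCCCCBr | starting material
3 | dilithiated propargyl alcohol (lithium 3-lithioprop-2-yn-1-olate) | [Li]C#CCO[Li] | intermediate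
4 | nonadec-2-yn-1-ol | CCCCCCCCCCCCCCCCC#CCO | intermediate
5 | dipotassium alkynide alkoxide of nonadec-18-yn-1-ol | [K]C#CCCCCCCCCCCCCCCCCCO[K] | intermediate
6 | nonadec-18-yn-1-ol | C#CCCCCCCCCCCCCCCCCCO | intermediate
7 | undec-10-ynoic acid | C#CCCCCCCCCC(=O)O | starting material
8 | nonadec-18-yn-1-yl undec-10-ynoate | C#CCCCCCCCCC(=O)OCCCCCCCCCCCCCCCCCC#C | intermediate
9 | triaconta-10,12-diyn-30-olide (1-oxacyclohentriaconta-11,13-diyn-2-one) | O=C1CCCCCCCCC#CC#CCCCCCCCCCCCCCCCCCO1 | intermediate
10 | triacontan-30-olide (1-oxacyclohentriacontan-2-one) | O=C1CCCCCCCCCCCCCCCCCCCCCCCCCCCCCO1 | target

**Total step count:** 5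
**Longest linear sequence:** 5 steps (from 1 and 2 to 10; 7 enters at step 3)

**Steps most likely to fail**

Step 4 (key step). Intermolecular coupling of two ester molecules may outrun ring closure, so that cyclic dimer and linear oligomers form, or the coupling may stall after metalation of only one terminus. Fallback: the C11–C12 bond is made first between two separate molecules by Cadiot–Chodkiewicz heterocoupling, and the ring is then closed at the ester C1–O bond by macrolactonisation. The fallback sets out from 6 and 7. Compound 6 is brominated at the alkyne terminus (NBS, AgNO3 cat., acetone, rt) to 19-bromononadec-18-yn-1-ol F1. F1 and 7 are coupled (CuCl cat., NH2OH·HCl, aqueous EtNH2, MeOH–THF, 0 °C to rt) to 30-hydroxytriaconta-10,12-diynoic acid F2. F2 is activated with 2,4,6-trichlorobenzoyl chloride and Et3N in THF as 30-hydroxytriaconta-10,12-diynoic 2,4,6-trichlorobenzoic anhydride F3 (not isolated), which is added slowly to DMAP in toluene at 80 °C (Yamaguchi macrolactonisation) to close the 31-membered ring. The fallback comes back to the route at 9, and step 5 follows unchanged.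

Step 2. The triple bond may travel incompletely over its sixteen positions, leaving internal alkyne and allene isomers that are hard to separate, because the long-chain potassium alkoxide dissolves poorly in the diamine or the base is partly quenched. Fallback: the triple bond is placed at the chain end by substitution with acetylide instead of being moved there. The fallback sets out from 1 through its dianion 3, made as in step 1. Dianion 3 is alkylated with an excess of commercial 1,14-dibromotetradecane (THF–DMPU, −78 °C to rt, then H2O) to 17-bromoheptadec-2-yn-1-ol F4. Hydrogenation (H2, PtO2, EtOAc, rt) should give 17-bromoheptadecan-1-ol F5. F5 and an excess of lithium acetylide–ethylenediamine complex LiC≡CH·H2NCH2CH2NH2 (DMSO, rt, then H2O) should give the C19 terminal alkynol. The fallback comes back to the route at 6.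

Step 1. Substitution at the waxy C16 bromide by the aggregated, sparingly soluble dianion may be slow, so that O-alkylation and E2 elimination take over. Fallback: the other propargylic bond is formed, by adding an alkynide to formaldehyde instead of alkylating the propargyl alcohol dianion. The fallback sets out from 2. Compound 2 and lithium acetylide–ethylenediamine complex (DMSO, rt) should give octadec-1-yne F6. Deprotonation with n-BuLi (THF, −78 °C) gives octadec-1-yn-1-yllithium F7 (not isolated), which adds to paraformaldehyde (CH2O)n (−78 °C to rt, then H2O). The fallback comes back to the route at 4.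

**Further compounds**
F1 | step 4 | 19-bromononadec-18-yn-1-ol | BrC#CCCCCCCCCCCCCCCCCCO
F2 | step 4 | 30-hydroxytriaconta-10,12-diynoic acid | OC(=O)CCCCCCCCC#CC#CCCCCCCCCCCCCCCCCCO
F3 | step 4 | 30-hydroxytriaconta-10,12-diynoic 2,4,6-trichlorobenzoic anhydride | O=C(OC(=O)c1c(Cl)cc(Cl)cc1Cl)CCCCCCCCC#CC#CCCCCCCCCCCCCCCCCCO
F4 | step 2 | 17-bromoheptadec-2-yn-1-ol | OCC#CCCCCCCCCCCCCCCBr
F5 | step 2 | 17-bromoheptadecan-1-ol | OCCCCCCCCCCCCCCCCCBr
F6 | step 1 | octadec-1-yne | C#CCCCCCCCCCCCCCCCC
F7 | step 1 | octadec-1-yn-1-yllithium | [Li]C#CCCCCCCCCCCCCCCCC
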